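Raising the bath from 35 °C to 60 °C speeds every step here, so I asked which gain counts for a catalyst that must turn many times while its reagent consumes itself.

- Saturday's: substrate 0.25 M; reagent 4.00 equiv; free catalyst 0.5 mol%; temperature 35 °C; time 10 min
- Tuesday's: substrate 0.25 M; reagent 4.00 equiv; free catalyst 0.5 mol%; temperature 60 °C; time 10 min

    catalyst intermediate A → spent catalyst (k1 = 0.00116 /s, Ea1 = 111 kJ/mol)
    substrate + catalyst intermediate A → catalyst intermediate B (k2 = 1.71 /M/s, Ea2 = 60.0 kJ/mol)
    reagent + free catalyst ⇌ catalyst intermediate A (K3 = 0.71 /M, k3 = 4.00 /M/s, Ea3 = 56.0 kJ/mol, ΔH3 = 42.0 kJ/mol)
    2 reagent → self-condensation product (k4 = 0.00718 /M/s, Ea4 = 54.0 kJ/mol)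
    catalyst intermediate B → free catalyst + target (k5 = 0.228 /s, Ea5 = 83.0 kJ/mol)
    (constants at 60 °C)

- for a step with 2 of a species take k times the square, and two of it per event
- constants are those at 60 °C; use the activation energies and enthalpies for any other temperature

* the best flask by amount of target, in percent of the substrate charged; "all alike" if 1.5 percentage points covers them all (Saturday's / Tuesday's / all alike)
* amount of target at the end, in percent of the substrate charged, Saturday's
* amount of target at the end, in percent of the substrate charged, Tuesday's

Each turn of the catalyst makes 0.5 mol% of the substrate charged, so the target is the loading times the turnover number. I held substrate at its charge and dropped the step to spent catalyst. I let reagent, as a fraction r of its charge, fall by self-condensation: r = 1/(1+u), where u counts the first half-lives of that step that have passed. A turn needs free catalyst to bind reagent and substrate then to capture the bound form before it falls back. I wrote these factors as powers of ten, for the whole run, so that they add: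

| Power of ten of | Saturday's | Tuesday's |
|---|---|---|
| bindings per catalyst at full reagent | 2.67 | 3.38 |
| share captured by substrate | −1.71 | −1.15 |
| u | 0.248 | 0.935 |
| bindings plus share minus u | 0.706 | 1.29 |

The last row, taken back out of logarithms, gives 5.08 for Saturday's and 19.6 for Tuesday's. I called this the turn ratio G, the turnovers earned per unit of the logarithm of the reagent's fall while reagent is thin.

Reading the columns against each other, going from Saturday's to Tuesday's, binding gains 0.710 of a power of ten and u gains 0.687. These two nearly cancel, so what remains is the capture share's 0.560, and G rises by a factor 3.86.

Plentiful reagent holds catalyst in bound forms, though. Let s be the bound forms per free catalyst at full reagent. The turn rate then goes as r/(1+sr), and summing it over the reagent's fall gives N = G ln(1+u/(1+s)). Saturday's has u = 1.77 and s = 0.952, so N = 3.28 and the target is 1.64%. Tuesday's has u = 8.62 and s = 1.90, so N = 27.1 and the target is 13.6%.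

The forecast named Tuesday's, with 1.5% and 11.7%, the latter below mine, holding that “the yield is set by turnovers”.

The flasks gave 1.57% on Saturday's and 12.2% on Tuesday's, so Tuesday's is the better one. The step I had dropped made no difference worth counting to Tuesday's target, though 7.07% of that flask's catalyst stood spent at 10.0 min. Tuesday's target divided by the loading is 24.4 turnovers, which is 1.24 times its turn ratio of 19.6. For a repeat of Saturday's at 50 °C, G comes to 11.8 and the reckoning to 6.34%, and that flask gave 6.06%.

The constants belong to no real substance.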